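**Abbreviations.** MOM = methoxymethyl; PMB = 4-methoxybenzyl; TBDPS = tert-butyldiphenylsilyl; Ar* = 2,5-bis(methoxymethoxy)phenyl; NBS/NCS = N-bromo-/N-chlorosuccinimide; DMPU = N,N'-dimethylpropyleneurea; TMEDA = N,N,N',N'-tetramethylethylenediamine; DCC = N,N'-dicyclohexylcarbodiimide; DMAP = 4-(dimethylamino)pyridine; TFA = trifluoroacetic acid; H2IMes = 1,3-dimesitylimidazolidin-2-ylidene.

## Analysis of the target

Target 32 is a 2,3,4,7-tetrahydrooxepine (ring atoms O1, C2, C3, C4, C5, C6, C7) whose only ring double bond, C5=C6, is trisubstituted, and C6 carries a two-methylene tether (Ca, Cb) to an (E)-trisubstituted alkene whose allylic CH2–O is esterified by (E)-4-hydroxycinnamic acid. C2 is the single stereocentre; it is fully substituted, carrying O1, the carboxyl carbon C1', the methylene Cα that leads to the 2,5-dihydroxyphenyl ketone, and ring carbon C3, and it is R (priorities O1 > C1' > Cα > C3). There is no second stereocentre to which C2 could be related, and its two carbon arms are both CH2 groups that differ only further out, so the configuration has to be brought in absolutely. The sensitive groups set the limits for the end game: O1 is β to the aryl ketone, so base can expel it by E1cB and open the ring, and O1–C7 and the coumarate C–O bond are both allylic. The acylhydroquinone is easily oxidised, and the enoate and the alkenes rule out hydrogenolysis and hydride. The hard points are the isolated oxygenated quaternary centre, the hindered tertiary ether inside a seven-membered ring, and a deprotection that is neither basic, reductive nor oxidative. The strategy rests on one feature: C2 with O1 and C1' is the α-carbon of an α-hydroxy acid whose two other substituents are methylenes, in other words a lactic acid whose methyl carbon (the future Cα) is bonded to an acyl-anion carbon and whose α-hydrogen is replaced by the C3–C5 chain.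

## Retrosynthetic reasoning

**Protecting-group level (32 ⇐ 31 ⇐ 30).** No skeletal bond is formed in the last two operations. Target 32 is traced to 31, in which the three phenols are MOM ethers and the acid is a PMB ester, so that one acid treatment frees everything without base, hydride, hydrogen or oxidant. Methyl ethers on the hydroquinone and a methyl ester at C1' would be simpler to carry, but neither could be removed at the end without destroying the allylic ester, the alkenes or the β-alkoxy ketone, so they are replaced from the start. Compound 31 comes from 30, in which the ketone is still a 1,3-dithiane. As long as it is, Cα has no acidifying neighbour and O1 cannot be expelled, so all basic steps are placed before this point.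

**Side-chain ester (30 ⇐ 27 + 29).** The ester is cut between the allylic oxygen and the cinnamoyl carbon. A cinnamate is both an acyl donor and a Michael acceptor and would not survive alkoxides, ylides or fluoride, so it enters last, as acid 29, onto primary allylic alcohol 27. Acid 29 comes from aldehyde 28 by a condensation that fixes the E geometry.

**Ring closure at C5=C6 (27 ⇐ 26 ⇐ 25).** The ring is opened at its only double bond, which leads to diene 25 with a vinyl group at C5 and a 1,1-disubstituted alkene at C6. A closure at O1–C7 by intramolecular allylic substitution could also attack C5 and give a tetrahydrofuran, whereas metathesis at the alkene has no regiochemical alternative. The ring itself forces C4 and C7 to be cis, and the quaternary C2 helps the closure. The forward reaction has to prefer the terminal and the 1,1-disubstituted alkene over the hindered trisubstituted one in the side chain. Desilylation of 26 then gives 27.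

**The C5 vinyl group (25 ⇐ 24 ⇐ 23).** The terminal alkene comes from aldehyde 24 by methylenation, and the aldehyde from the dioxolane of 23. C5 travels as an acetal because a four-carbon alkenyl electrophile would eliminate instead of alkylating an enolate, whereas the acetal iodide 10 is a well-behaved primary electrophile.

**The O1–C7 ether (23 ⇐ 14 + 21).** The ether is cut at O1–C7, which gives tertiary alcohol 14 and allylic chloride 21. The bond is made intermolecularly while the ketone is masked and before the aldehyde is set free, so that no lactol can form. Both allyl termini of 21 are CH2 groups, so direct and allylic displacement lead to the same ether. The forward reaction must alkylate a hindered tertiary alkoxide.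

**Side-chain fragment (21 ⇐ 20 ⇐ 19 ⇐ 18 ⇐ 15 + 16).** The fragment is cut at Ca–Cb, which gives the dianion of methallyl alcohol 15 and prenyl bromide 16. The allylic alcohol of 18 becomes the chloride of 19, and an allylic oxidation of the E-methyl group of the gem-dimethyl alkene gives 20 with the required E geometry. Silylation gives 21.

**Release of the auxiliary (14 ⇐ 13).** The α-hydroxy ester 14 is the opened form of dioxolanone 13. Opening with the alkoxide of the ester alcohol sets pivalaldehyde 2 free and installs the acid protecting group in the same step.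

**Key disconnection (13 ⇐ 8 + 5 + 10).** Both carbon–carbon bonds to the C2 unit are cut in one operation: the bond from Cα to the future ketone carbon and the C2–C3 bond. This leaves the acyl-anion equivalent 8, the methylene dioxolanone 5 and iodide 10. The gain is that the whole carbon environment of the stereocentre is assembled in one flask, with the configuration relayed from 1 through the tert-butyl acetal. Both arms arrive masked (dithiane, dioxolane), which is what allows the basic steps that follow. The forward reaction has to add 1,4 and not 1,2, and has to alkylate the resulting enolate anti to tert-butyl.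

**Precursors (5 ⇐ 4 ⇐ 3 ⇐ 1 + 2; 8 ⇐ 7 ⇐ 6; 10 ⇐ 9).** Compound 5 comes from (R)-lactic acid 1 and 2 by acetalisation, bromination and elimination. The R acid is required because entry of the C3 arm anti to tert-butyl in the (2R) acetal gives R at C2. Dithiane 8 comes from aldehyde 6 by thioacetalisation and then MOM protection, in that order because the Lewis acid of the first step would strip MOM groups. Iodide 10 comes from bromide 9 by halide exchange.

## Alternatives that were turned down

Alternative 1: vinylsilane-terminated closure at C6–C7.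
- Disconnection and key step: the ring is cut at C6–C7. The tertiary alcohol would be carried as its (2-methoxyethoxy)methyl ether A2, which holds a (Z)-vinylsilane at C5=C6. The Lewis acid SnCl4 A3 would strip the methoxyethoxy group and leave the cation O1=C7H2. The silicon-bearing C6 attacks it, positive charge develops at C5 β to silicon, and loss of the silyl group gives the ring alkene of A1.
- For it: O1–C7 is made by a simple acetal-type protection of the tertiary alcohol, which is easier than the alkylation of step 13. The silane dictates position and geometry of the ring alkene. No ruthenium catalyst has to coexist with sulfur. On these points it is as strong as or stronger than the chosen route.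
- Against it: the disconnection does not address C2, so a separate enantioselective synthesis of the tertiary α-hydroxy ester is still needed. A stereodefined trisubstituted vinylsilane carrying the whole side chain costs several steps. In A2 the aryl ketone is free, so the Lewis acid can chelate ketone, ester and ether oxygens and promote loss of O1, and the ketone oxygen or the dimethoxyarene can capture the cation. The methyl ethers and methyl ester of A1 cannot be removed without harming the allylic ester and alkenes, and the pivalate has to be exchanged.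
- Comparison: the chosen strategy gives absolute control of C2 and a protecting-group set that can come off, and pays with a harder etherification.

Alternative 2: three-component carbomagnesiation for the ring alkene.
- Disconnection and key step: the C5=C6 unit is built as an acyclic alkene. The side-chain Grignard reagent A5, with CuBr·SMe2 A8 as catalyst, would add in anti fashion to prop-2-yn-1-ol A6 (present as its magnesium alkoxide), which makes the C6–Ca bond. The vinyl–magnesium bond held by the alkoxide would then be alkylated by oxirane A7, which makes C4–C5 and places C4 cis to C7 in diol A4.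
- For it: the alkene geometry follows from the mechanism, the side chain enters as a simple nucleophile, and the materials are cheap. It reaches the C3–C7 unit in fewer steps than the four-step fragment 21 plus metathesis, and is stronger there.
- Against it: A4 contains no C2. The stereocentre would still have to be made by joining an electrophile derived from C3 to a chiral α-hydroxy-acid enolate equivalent and then adding the Cα arm, that is, two successive alkylations of the same kind of auxiliary. The two primary alcohols of A4 must be told apart. The later O1–C7 closure is an intramolecular allylic substitution that can go to C5 and give a five-membered ring. Opening an epoxide with a vinylmagnesium species is slow.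
- Comparison: the risk is spread over several steps, whereas the chosen route concentrates it in step 7 and closes the ring where no regiochemical choice exists.

Alternative 3: carbenoid O–H insertion at O1–C7.
- Disconnection and key step: the ring is cut at O1–C7 of an oxepan-6-one. The terminal diazoketone A10 would be decomposed by the catalyst Rh2(OAc)4 A11. The metal carbenoid formed at C7 is captured by the tertiary hydroxyl at C2 (formal O–H insertion), which gives oxepanone A9.
- For it: intramolecular O–H insertion is one of the few reliable ways to etherify a hindered tertiary alcohol, and it forms seven-membered cyclic ethers well. On the O1–C7 bond it is stronger than step 13.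
- Against it: A9 has a ketone at C6 where the target has the C5=C6 alkene with its side chain. Adding a side-chain organometallic to C6 beside an ester and dehydrating can give three alkenes (C5=C6, C6=C7, exocyclic). The enol triflate route needs enolisation toward C5 against the more acidic C7 next to oxygen, followed by an sp2–sp3 coupling. Neither is regiochemically secure and both add steps. The diazoketone needs an acyl-activation and diazo-transfer sequence, C2 again has to come from elsewhere, and the methyl ethers raise the same end-game problem as in alternative 1.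
- Comparison: the chosen route closes the ring at the alkene itself, so its position is not in question, and it takes the stereocentre from lactic acid.

Key step: step 7

Assumption: the target is taken as the (2R) enantiomer with both acyclic C=C bonds E, and 28 is taken as a catalogue compound.

## Route

Step 1
Reactants: 1 (R)-lactic acid; 2 pivalaldehyde
Product: 3 (2R,5R)-2-tert-butyl-5-methyl-1,3-dioxolan-4-one (cis)
Conditions: p-TsOH·H2O (cat.), H2SO4 (cat.), pentane, reflux, Dean–Stark; crystallisation from Et2O/pentane, −78 °C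
Reagents that add atoms: none
Why: Acid-catalysed acetalisation of the α-hydroxy acid; the lactate centre directs the new acetal carbon so that tert-butyl and methyl are cis (thermodynamic preference), and low-temperature crystallisation should remove the trans isomer.

Step 2
Reactants: 3 (2R,5R)-2-tert-butyl-5-methyl-1,3-dioxolan-4-one
Product: 4 (2S,5S)-5-bromo-2-tert-butyl-5-methyl-1,3-dioxolan-4-one (bromine trans to tert-butyl; the acetal carbon is unchanged in space, its descriptor changes only through the priority of bromine)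
Conditions: NBS, AIBN (cat.), CCl4, reflux
Reagents that add atoms: N-bromosuccinimide, O=C1CCC(=O)N1Br
Why: Wohl–Ziegler radical bromination at the only captodatively activated C–H (C5, between ring oxygen and carbonyl); from here on the acetal carbon alone carries the chirality.

Step 3
Reactants: 4 (2S,5S)-5-bromo-2-tert-butyl-5-methyl-1,3-dioxolan-4-one
Product: 5 (2R)-2-tert-butyl-5-methylidene-1,3-dioxolan-4-one
Conditions: Et3N, Et2O, 0 °C → rt
Reagents that add atoms: none
Why: E2 dehydrobromination can only run toward the methyl group and gives the exocyclic captodative alkene; the product polymerises easily and is kept cold and used soon.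

Step 4
Reactants: 6 2,5-dihydroxybenzaldehyde
Product: 7 2-(1,3-dithian-2-yl)benzene-1,4-diol
Conditions: HS(CH2)3SH, BF3·OEt2 (cat.), CH2Cl2/Et2O, 0 °C → rt
Reagents that add atoms: propane-1,3-dithiol, SCCCS
Why: Lewis-acid-catalysed thioacetalisation of an aryl aldehyde; it is run on the free phenols because acetal-type phenol protecting groups would not survive BF3·OEt2.

Step 5
Reactants: 7 2-(1,3-dithian-2-yl)benzene-1,4-diol
Product: 8 2-[2,5-bis(methoxymethoxy)phenyl]-1,3-dithiane
Conditions: MOMCl, i-Pr2NEt, CH2Cl2, 0 °C → rt, argon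
Reagents that add atoms: chloromethyl methyl ether, COCCl
Why: Williamson-type O-alkylation of both phenols; MOM ethers withstand n-BuLi, alkoxides and ylides and are removed by acid at the end.

Step 6
Reactants: 9 2-(2-bromoethyl)-1,3-dioxolane
Product: 10 2-(2-iodoethyl)-1,3-dioxolane
Conditions: NaI, NaHCO3 (cat.), acetone, reflux
Reagents that add atoms: sodium iodide, [Na+].[I-]
Why: Finkelstein exchange driven by precipitation of NaBr; the iodide is needed because the hindered enolate of step 7 alkylates slowly.

Step 7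
Reactants: 8 2-[2,5-bis(methoxymethoxy)phenyl]-1,3-dithiane; 5 (2R)-2-tert-butyl-5-methylidene-1,3-dioxolan-4-one; 10 2-(2-iodoethyl)-1,3-dioxolane
Product: 13 (2R,5R)-5-{[2-(Ar*)-1,3-dithian-2-yl]methyl}-2-tert-butyl-5-[2-(1,3-dioxolan-2-yl)ethyl]-1,3-dioxolan-4-one, via lithiated dithiane 11 (not isolated), via lithium enolate 12 (not isolated)
Conditions: n-BuLi, THF, −78 → −20 °C; DMPU, −78 °C; 5 (slow addition); then 10 (3 equiv), −78 → −30 °C; aq. NH4Cl
Reagents that add atoms: none
Why: Proposed new method: deprotonation of 8 at the benzylic, doubly sulfur-stabilised carbon gives the soft delocalised anion 11, which in THF/DMPU should add to the terminal CH2 of the captodative alkene of 5 (Michael addition, forming the bond from Cα to the masked ketone carbon) and not to the lactone carbonyl. The lithium enolate 12 that results is planar at C5 of the dioxolanone, the tert-butyl group on the acetal carbon blocks one face, and the primary iodide 10 is attacked by SN2 from the other face (the C2–C3 bond of the target). The closest known reaction types are the one-flask conjugate addition of lithiated 2-aryl-1,3-dithianes to butenolides with trapping of the enolate, polar and radical conjugate additions to 5-alkylidene-2-tert-butyl-1,3-dioxolan-4-ones, and the anti-selective alkylation of 5-monosubstituted 2-tert-butyl-1,3-dioxolan-4-one enolates; their combination on 5 in one flask has not been described. No ring is closed. The one new stereocentre (C5 of the dioxolanone, C2 of the target) is controlled by the acetal stereocentre that stems from 1: with the (2R) acetal and entry of the C3 arm anti to tert-butyl it becomes R, as the target requires. The step needs 1,4- over 1,2-addition (soft anion, DMPU, low temperature), suppression of anionic oligomerisation of 5 (slow addition of 5 to a slight excess of 11), and alkylation that outruns fragmentation of 12 (excess iodide, DMPU, temperature kept at or below −30 °C).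

Step 8
Reactants: 13 (2R,5R)-5-{[2-(Ar*)-1,3-dithian-2-yl]methyl}-2-tert-butyl-5-[2-(1,3-dioxolan-2-yl)ethyl]-1,3-dioxolan-4-one
Product: 14 PMB (2R)-2-{[2-(Ar*)-1,3-dithian-2-yl]methyl}-4-(1,3-dioxolan-2-yl)-2-hydroxybutanoate
Conditions: 4-MeOC6H4CH2OH (5 equiv), NaH (0.2 equiv), THF, 0 °C → rt
Reagents that add atoms: 4-methoxybenzyl alcohol, COc1ccc(CO)cc1
Why: Alkoxide attack on the activated lactone carbonyl (transesterification); the hemiacetal alkoxide set free collapses to 2 and the tertiary alkoxide, which regenerates the nucleophile, so catalytic base suffices. The stereocentre is not touched and the PMB ester can later be removed by acid instead of hydroxide.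

Step 9
Reactants: 15 2-methylprop-2-en-1-ol (methallyl alcohol); 16 1-bromo-3-methylbut-2-ene (prenyl bromide)
Product: 18 6-methyl-2-methylidenehept-5-en-1-ol, via dilithiated methallyl alcohol 17 (not isolated)
Conditions: n-BuLi (2.2 equiv), TMEDA, Et2O/hexane, 0 °C → rt; then 16, −78 °C → rt; H2O
Reagents that add atoms: none
Why: Double deprotonation (O–H, then the allylic methyl group) gives an allyl anion with two equivalent CH2 termini, which is alkylated by SN2 at the primary carbon of the allylic bromide.

Step 10
Reactants: 18 6-methyl-2-methylidenehept-5-en-1-ol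
Product: 19 2-(chloromethyl)-6-methylhepta-1,5-diene
Conditions: PPh3, NCS, CH2Cl2, 0 °C → rt
Reagents that add atoms: N-chlorosuccinimide, O=C1CCC(=O)N1Cl
Why: Appel-type chlorination through the alkoxyphosphonium salt; SN2 and SN2' displacement give the same chloride because the allyl termini are equivalent.

Step 11
Reactants: 19 2-(chloromethyl)-6-methylhepta-1,5-diene
Product: 20 (2E)-6-(chloromethyl)-2-methylhepta-2,6-dien-1-ol
Conditions: SeO2 (cat.), t-BuOOH, salicylic acid (cat.), CH2Cl2, rt
Reagents that add atoms: tert-butyl hydroperoxide, CC(C)(C)OO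
Why: Catalytic SeO2 allylic oxidation (ene reaction, then [2,3]-sigmatropic shift) attacks the more electron-rich trisubstituted alkene at its E-methyl group, which sets the (E)-allylic alcohol; the 1,1-disubstituted alkene is deactivated by the chloromethyl group.

Step 12
Reactants: 20 (2E)-6-(chloromethyl)-2-methylhepta-2,6-dien-1-ol
Product: 21 tert-butyl{[(2E)-6-(chloromethyl)-2-methylhepta-2,6-dien-1-yl]oxy}diphenylsilane
Conditions: TBDPSCl, imidazole, CH2Cl2, 0 °C → rt
Reagents that add atoms: tert-butyl(chloro)diphenylsilane, CC(C)(C)[Si](Cl)(c1ccccc1)c1ccccc1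
Why: Standard silylation of a primary alcohol; TBDPS is chosen because it survives NaH in step 13 and the aqueous acid of step 14.

Step 13
Reactants: 14 PMB (2R)-2-{[2-(Ar*)-1,3-dithian-2-yl]methyl}-4-(1,3-dioxolan-2-yl)-2-hydroxybutanoate; 21 tert-butyl{[(2E)-6-(chloromethyl)-2-methylhepta-2,6-dien-1-yl]oxy}diphenylsilane
Product: 23 PMB (2R)-2-{[2-(Ar*)-1,3-dithian-2-yl]methyl}-2-{[(5E)-7-(TBDPS-oxy)-6-methyl-2-methylidenehept-5-en-1-yl]oxy}-4-(1,3-dioxolan-2-yl)butanoate, via sodium alkoxide 22 (not isolated)
Conditions: NaH, DMF, 0 °C; then 21, n-Bu4NI (cat.), 0 °C → rt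
Reagents that add atoms: none
Why: Williamson ether synthesis: the sodium alkoxide 22 displaces the allylic chloride (activated in the flask as the iodide), and SN2 and SN2' give the same ether. With the ketone held as a dithiane the alkoxide has no β-elimination pathway.

Step 14
Reactants: 23 PMB (2R)-2-{[2-(Ar*)-1,3-dithian-2-yl]methyl}-2-{[(5E)-7-(TBDPS-oxy)-6-methyl-2-methylidenehept-5-en-1-yl]oxy}-4-(1,3-dioxolan-2-yl)butanoate
Product: 24 PMB (2R)-2-{[2-(Ar*)-1,3-dithian-2-yl]methyl}-2-{[(5E)-7-(TBDPS-oxy)-6-methyl-2-methylidenehept-5-en-1-yl]oxy}-5-oxopentanoate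
Conditions: 1 M HCl, THF, rt
Reagents that add atoms: water, O
Why: Acid-catalysed acetal hydrolysis; under dilute aqueous acid at room temperature the aliphatic dioxolane should be more labile than the aryl MOM ethers, the TBDPS ether, the ester and the dithiane, and no lactol can form because O1 is already an ether.

Step 15
Reactants: 24 PMB (2R)-2-{[2-(Ar*)-1,3-dithian-2-yl]methyl}-2-{[(5E)-7-(TBDPS-oxy)-6-methyl-2-methylidenehept-5-en-1-yl]oxy}-5-oxopentanoate
Product: 25 PMB (2R)-2-{[2-(Ar*)-1,3-dithian-2-yl]methyl}-2-{[(5E)-7-(TBDPS-oxy)-6-methyl-2-methylidenehept-5-en-1-yl]oxy}hex-5-enoate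
Conditions: Ph3PCH3Br, KN(SiMe3)2, THF, 0 °C; then 24, −78 → 0 °C
Reagents that add atoms: methyltriphenylphosphonium bromide, C[P+](c1ccccc1)(c1ccccc1)c1ccccc1.[Br-]
Why: Wittig methylenation of an unhindered aldehyde with the non-stabilised ylide at low temperature, where the hindered ester does not react.

Step 16
Reactants: 25 PMB (2R)-2-{[2-(Ar*)-1,3-dithian-2-yl]methyl}-2-{[(5E)-7-(TBDPS-oxy)-6-methyl-2-methylidenehept-5-en-1-yl]oxy}hex-5-enoate
Product: 26 PMB (2R)-2-{[2-(Ar*)-1,3-dithian-2-yl]methyl}-6-[(3E)-5-(TBDPS-oxy)-4-methylpent-3-en-1-yl]-2,3,4,7-tetrahydrooxepine-2-carboxylate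
Conditions: RuCl2(=CHPh)(H2IMes)(PCy3) (second-generation Grubbs catalyst, 10 mol %), toluene (2 mM), 80 °C
Reagents that add atoms: none
Why: Ring-closing olefin metathesis between the monosubstituted alkene (initiation site) and the 1,1-disubstituted alkene gives the seven-membered ring with its trisubstituted C5=C6 bond and ethene. The quaternary C2 favours closure, the cis ring geometry is forced, and the hindered trisubstituted side-chain alkene should stay out.

Step 17
Reactants: 26 PMB (2R)-2-{[2-(Ar*)-1,3-dithian-2-yl]methyl}-6-[(3E)-5-(TBDPS-oxy)-4-methylpent-3-en-1-yl]-2,3,4,7-tetrahydrooxepine-2-carboxylate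
Product: 27 PMB (2R)-2-{[2-(Ar*)-1,3-dithian-2-yl]methyl}-6-[(3E)-5-hydroxy-4-methylpent-3-en-1-yl]-2,3,4,7-tetrahydrooxepine-2-carboxylate
Conditions: n-Bu4NF, AcOH, THF, 0 °C → rt
Reagents that add atoms: none
Why: Fluoride cleavage of the silyl ether, buffered with acetic acid; with the ketone still masked no base-induced loss of O1 is possible.

Step 18
Reactants: 28 4-(methoxymethoxy)benzaldehyde
Product: 29 (2E)-3-[4-(methoxymethoxy)phenyl]prop-2-enoic acid
Conditions: CH2(CO2H)2, pyridine, piperidine (cat.), 90 °C
Reagents that add atoms: malonic acid, OC(=O)CC(=O)O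
Why: Knoevenagel–Doebner condensation with decarboxylation gives the (E)-cinnamic acid; the MOM ether is stable to pyridine.

Step 19
Reactants: 27 PMB (2R)-2-{[2-(Ar*)-1,3-dithian-2-yl]methyl}-6-[(3E)-5-hydroxy-4-methylpent-3-en-1-yl]-2,3,4,7-tetrahydrooxepine-2-carboxylate; 29 (2E)-3-[4-(methoxymethoxy)phenyl]prop-2-enoic acid
Product: 30 PMB (2R)-2-{[2-(Ar*)-1,3-dithian-2-yl]methyl}-6-[(3E)-5-{[(2E)-3-(4-(methoxymethoxy)phenyl)prop-2-enoyl]oxy}-4-methylpent-3-en-1-yl]-2,3,4,7-tetrahydrooxepine-2-carboxylate
Conditions: DCC, DMAP (cat.), CH2Cl2, 0 °C → rt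
Reagents that add atoms: none
Why: Steglich esterification of the primary allylic alcohol; the cinnamate is introduced only now because it would not survive the alkoxide, ylide and fluoride steps.

Step 20
Reactants: 30 PMB (2R)-2-{[2-(Ar*)-1,3-dithian-2-yl]methyl}-6-[(3E)-5-{[(2E)-3-(4-(methoxymethoxy)phenyl)prop-2-enoyl]oxy}-4-methylpent-3-en-1-yl]-2,3,4,7-tetrahydrooxepine-2-carboxylate
Product: 31 PMB (2R)-2-[2-(Ar*)-2-oxoethyl]-6-[(3E)-5-{[(2E)-3-(4-(methoxymethoxy)phenyl)prop-2-enoyl]oxy}-4-methylpent-3-en-1-yl]-2,3,4,7-tetrahydrooxepine-2-carboxylate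
Conditions: MeI, CaCO3, MeCN/H2O (9:1), 45 °C
Reagents that add atoms: water, O
Why: Alkylative hydrolysis of the dithiane (S-methylation, opening to the benzylic thionium ion stabilised by the dialkoxyaryl ring, capture by water) under near-neutral conditions that leave alkenes, esters and MOM ethers alone.

Step 21
Reactants: 31 PMB (2R)-2-[2-(Ar*)-2-oxoethyl]-6-[(3E)-5-{[(2E)-3-(4-(methoxymethoxy)phenyl)prop-2-enoyl]oxy}-4-methylpent-3-en-1-yl]-2,3,4,7-tetrahydrooxepine-2-carboxylate
Product: 32 (2R)-2-[2-(2,5-dihydroxyphenyl)-2-oxoethyl]-6-[(3E)-5-{[(2E)-3-(4-hydroxyphenyl)prop-2-enoyl]oxy}-4-methylpent-3-en-1-yl]-2,3,4,7-tetrahydrooxepine-2-carboxylic acid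
Conditions: TFA/CH2Cl2 (1:4), anisole, H2O (5 equiv), 0 °C → rt
Reagents that add atoms: none
Why: Acidolysis removes the PMB ester (benzylic cation, trapped by anisole) and the three MOM ethers in one operation without base, oxidant or reductant. Both alkenes carry allylic oxygen substituents that lower their basicity, and C2 is not involved.

## Compound list

1 | (R)-lactic acid, (2R)-2-hydroxypropanoic acid | C[C@@H](O)C(=O)O | starting material
2 | pivalaldehyde, 2,2-dimethylpropanal | CC(C)(C)C=O | starting material
3 | (2R,5R)-2-tert-butyl-5-methyl-1,3-dioxolan-4-one | C[C@@H]1C(=O)O[C@H](C(C)(C)C)O1 | intermediate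
4 | (2S,5S)-5-bromo-2-tert-butyl-5-methyl-1,3-dioxolan-4-one | C[C@]1(Br)C(=O)O[C@H](C(C)(C)C)O1 | intermediate
5 | (2R)-2-tert-butyl-5-methylidene-1,3-dioxolan-4-one | C=C1C(=O)O[C@H](C(C)(C)C)O1 | intermediate
6 | 2,5-dihydroxybenzaldehyde | O=Cc1cc(O)ccc1O | starting material
7 | 2-(1,3-dithian-2-yl)benzene-1,4-diol | Oc1ccc(O)c(c1)C1SCCCS1 | intermediate
8 | 2-[2,5-bis(methoxymethoxy)phenyl]-1,3-dithiane | COCOc1ccc(OCOC)c(c1)C1SCCCS1 | intermediate
9 | 2-(2-bromoethyl)-1,3-dioxolane | BrCCC1OCCO1 | starting material
10 | 2-(2-iodoethyl)-1,3-dioxolane | ICCC1OCCO1 | intermediate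
11 | 2-[2,5-bis(methoxymethoxy)phenyl]-2-lithio-1,3-dithiane | [Li]C1(SCCCS1)c1cc(OCOC)ccc1OCOC | intermediate (not isolated)
12 | lithium enolate of (2R)-5-{[2-(2,5-bis(methoxymethoxy)phenyl)-1,3-dithian-2-yl]methyl}-2-tert-butyl-1,3-dioxolan-4-one | COCOc1ccc(OCOC)c(c1)C1(CC2=C(O[Li])O[C@H](C(C)(C)C)O2)SCCCS1 | intermediate (not isolated)
13 | (2R,5R)-5-{[2-(2,5-bis(methoxymethoxy)phenyl)-1,3-dithian-2-yl]methyl}-2-tert-butyl-5-[2-(1,3-dioxolan-2-yl)ethyl]-1,3-dioxolan-4-one | O1CCOC1CC[C@@]2(CC3(SCCCS3)c4cc(OCOC)ccc4OCOC)C(=O)O[C@H](C(C)(C)C)O2 | intermediate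
14 | 4-methoxybenzyl (2R)-2-{[2-(2,5-bis(methoxymethoxy)phenyl)-1,3-dithian-2-yl]methyl}-4-(1,3-dioxolan-2-yl)-2-hydroxybutanoate | O1CCOC1CC[C@@](O)(CC2(SCCCS2)c2cc(OCOC)ccc2OCOC)C(=O)OCc1ccc(OC)cc1 | intermediate
15 | 2-methylprop-2-en-1-ol | CC(=C)CO | starting material
16 | 1-bromo-3-methylbut-2-ene | CC(C)=CCBr | starting material
17 | lithium 2-(lithiomethyl)prop-2-en-1-olate | [Li]CC(=C)CO[Li] | intermediate (not isolated)
18 | 6-methyl-2-methylidenehept-5-en-1-ol | OCC(=C)CCC=C(C)C | intermediate
19 | 2-(chloromethyl)-6-methylhepta-1,5-diene | ClCC(=C)CCC=C(C)C | intermediate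
20 | (2E)-6-(chloromethyl)-2-methylhepta-2,6-dien-1-ol | OC/C(C)=C/CCC(=C)CCl | intermediate
21 | tert-butyl{[(2E)-6-(chloromethyl)-2-methylhepta-2,6-dien-1-yl]oxy}diphenylsilane | ClCC(=C)CC/C=C(\C)CO[Si](c1ccccc1)(c1ccccc1)C(C)(C)C | intermediate
22 | sodium alkoxide of 14 | O1CCOC1CC[C@@](O[Na])(CC2(SCCCS2)c2cc(OCOC)ccc2OCOC)C(=O)OCc1ccc(OC)cc1 | intermediate (not isolated)
23 | 4-methoxybenzyl (2R)-2-{[2-(2,5-bis(methoxymethoxy)phenyl)-1,3-dithian-2-yl]methyl}-2-{[(5E)-7-(tert-butyldiphenylsilyloxy)-6-methyl-2-methylidenehept-5-en-1-yl]oxy}-4-(1,3-dioxolan-2-yl)butanoate | O1CCOC1CC[C@@](OCC(=C)CC/C=C(\C)CO[Si](c3ccccc3)(c3ccccc3)C(C)(C)C)(CC2(SCCCS2)c2cc(OCOC)ccc2OCOC)C(=O)OCc1ccc(OC)cc1 | intermediate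
24 | 4-methoxybenzyl (2R)-2-{[2-(2,5-bis(methoxymethoxy)phenyl)-1,3-dithian-2-yl]methyl}-2-{[(5E)-7-(tert-butyldiphenylsilyloxy)-6-methyl-2-methylidenehept-5-en-1-yl]oxy}-5-oxopentanoate | O=CCC[C@@](OCC(=C)CC/C=C(\C)CO[Si](c3ccccc3)(c3ccccc3)C(C)(C)C)(CC2(SCCCS2)c2cc(OCOC)ccc2OCOC)C(=O)OCc1ccc(OC)cc1 | intermediate
25 | 4-methoxybenzyl (2R)-2-{[2-(2,5-bis(methoxymethoxy)phenyl)-1,3-dithian-2-yl]methyl}-2-{[(5E)-7-(tert-butyldiphenylsilyloxy)-6-methyl-2-methylidenehept-5-en-1-yl]oxy}hex-5-enoate | C=CCC[C@@](OCC(=C)CC/C=C(\C)CO[Si](c3ccccc3)(c3ccccc3)C(C)(C)C)(CC2(SCCCS2)c2cc(OCOC)ccc2OCOC)C(=O)OCc1ccc(OC)cc1 | intermediate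
26 | 4-methoxybenzyl (2R)-2-{[2-(2,5-bis(methoxymethoxy)phenyl)-1,3-dithian-2-yl]methyl}-6-[(3E)-5-(tert-butyldiphenylsilyloxy)-4-methylpent-3-en-1-yl]-2,3,4,7-tetrahydrooxepine-2-carboxylate | C/C(=C\CCC1=CCC[C@@](CC2(SCCCS2)c2cc(OCOC)ccc2OCOC)(C(=O)OCc2ccc(OC)cc2)OC1)CO[Si](c1ccccc1)(c1ccccc1)C(C)(C)C | intermediate
27 | 4-methoxybenzyl (2R)-2-{[2-(2,5-bis(methoxymethoxy)phenyl)-1,3-dithian-2-yl]methyl}-6-[(3E)-5-hydroxy-4-methylpent-3-en-1-yl]-2,3,4,7-tetrahydrooxepine-2-carboxylate | C/C(=C\CCC1=CCC[C@@](CC2(SCCCS2)c2cc(OCOC)ccc2OCOC)(C(=O)OCc2ccc(OC)cc2)OC1)CO | intermediate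
28 | 4-(methoxymethoxy)benzaldehyde | COCOc1ccc(C=O)cc1 | starting material
29 | (2E)-3-[4-(methoxymethoxy)phenyl]prop-2-enoic acid | COCOc1ccc(/C=C/C(=O)O)cc1 | intermediate
30 | 4-methoxybenzyl (2R)-2-{[2-(2,5-bis(methoxymethoxy)phenyl)-1,3-dithian-2-yl]methyl}-6-[(3E)-5-{[(2E)-3-(4-(methoxymethoxy)phenyl)prop-2-enoyl]oxy}-4-methylpent-3-en-1-yl]-2,3,4,7-tetrahydrooxepine-2-carboxylate | C/C(=C\CCC1=CCC[C@@](CC2(SCCCS2)c2cc(OCOC)ccc2OCOC)(C(=O)OCc2ccc(OC)cc2)OC1)COC(=O)/C=C/c1ccc(OCOC)cc1 | intermediate
31 | 4-methoxybenzyl (2R)-2-{2-[2,5-bis(methoxymethoxy)phenyl]-2-oxoethyl}-6-[(3E)-5-{[(2E)-3-(4-(methoxymethoxy)phenyl)prop-2-enoyl]oxy}-4-methylpent-3-en-1-yl]-2,3,4,7-tetrahydrooxepine-2-carboxylate | C/C(=C\CCC1=CCC[C@@](CC(=O)c2cc(OCOC)ccc2OCOC)(C(=O)OCc2ccc(OC)cc2)OC1)COC(=O)/C=C/c1ccc(OCOC)cc1 | intermediate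
32 | (2R)-2-[2-(2,5-dihydroxyphenyl)-2-oxoethyl]-6-[(3E)-5-{[(2E)-3-(4-hydroxyphenyl)prop-2-enoyl]oxy}-4-methylpent-3-en-1-yl]-2,3,4,7-tetrahydrooxepine-2-carboxylic acid (CNP0602535.1) | C/C(=C\CCC1=CCC[C@@](CC(=O)c2cc(O)ccc2O)(C(=O)O)OC1)COC(=O)/C=C/c1ccc(O)cc1 | target

## Step count and risk

Total: 21 steps. Longest linear sequence: 13 steps (1, 2, 3, 7, 8, 13, 14, 15, 16, 17, 19, 20, 21).

**Step 7 (key step, proposed new method).**
What may go wrong: anionic oligomerisation of 5 when enolate 12 adds to further 5; competing attack of 11 at the lactone carbonyl; alkylation so slow that 12 fragments or that 10 loses HI by E2.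
Fallback (known chemistry; it sets out from 9 and 8 and comes back to the route at 14): Bromide 9 is converted with Mg in THF (below 30 °C) into [2-(1,3-dioxolan-2-yl)ethyl]magnesium bromide F1. Of this reagent 2.5 equivalents are added across prop-2-yn-1-ol A6 under CuI catalysis (the first equivalent is spent on the O–H), and protonation of the vinylmagnesium product gives 4-(1,3-dioxolan-2-yl)-2-methylidenebutan-1-ol F2. Sharpless asymmetric epoxidation (Ti(O-i-Pr)4, L-(+)-diethyl tartrate, t-BuOOH, 4 Å sieves, CH2Cl2, −20 °C) gives [(2S)-2-[2-(1,3-dioxolan-2-yl)ethyl]oxiran-2-yl]methanol F3. Anion 11, made from 8 as in step 7 (2.2 equiv, THF/DMPU, −78 → 0 °C), opens the epoxide at its CH2 carbon, forming the Cα bond and giving (2R)-2-{[2-(2,5-bis(methoxymethoxy)phenyl)-1,3-dithian-2-yl]methyl}-4-(1,3-dioxolan-2-yl)butane-1,2-diol F4. Parikh–Doering oxidation of the primary alcohol gives (2R)-2-{[2-(2,5-bis(methoxymethoxy)phenyl)-1,3-dithian-2-yl]methyl}-4-(1,3-dioxolan-2-yl)-2-hydroxybutanal F5. Pinnick oxidation (NaClO2, NaH2PO4, excess 2-methylbut-2-ene) gives (2R)-2-{[2-(2,5-bis(methoxymethoxy)phenyl)-1,3-dithian-2-yl]methyl}-4-(1,3-dioxolan-2-yl)-2-hydroxybutanoic acid F6. O-Alkylation of this acid with 4-methoxybenzyl chloride and Cs2CO3 in DMF gives 14. The stereocentre then comes from the epoxidation catalyst and not from lactic acid.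

**Step 13.**
What may go wrong: slow alkylation of the hindered tertiary alkoxide, which leaves time for intermolecular transesterification at the PMB ester and for decomposition of the allylic halide.
Fallback (it sets out from 14 and 21 and comes back at 23): allylic etherification under palladium catalysis. Alcohol 14 is converted with Et2Zn (0.5 equiv, THF, 0 °C) into zinc bis{(2R)-2-{[2-(2,5-bis(methoxymethoxy)phenyl)-1,3-dithian-2-yl]methyl}-4-(1,3-dioxolan-2-yl)-1-[(4-methoxyphenyl)methoxy]-1-oxobutan-2-olate} F7. This is treated with 21 and zerovalent palladium (Pd(PPh3)4, 5 mol %) at rt. The 2-substituted π-allyl ligand has two equivalent CH2 termini, so only ether 23 can form, and a cationic allyl complex is far less sensitive to the bulk of the nucleophile than an sp3 carbon.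

**Step 16.**
What may go wrong: coordination of the dithiane sulfur atoms to ruthenium stalls the catalyst; slow closure onto the 1,1-disubstituted alkene lets the terminal alkene dimerise.
Fallback (it sets out from 25 and comes back at 31): the sulfur is removed before the metathesis. MeI/CaCO3 in aqueous MeCN converts 25 into 4-methoxybenzyl (2R)-2-{2-[2,5-bis(methoxymethoxy)phenyl]-2-oxoethyl}-2-{[(5E)-7-(tert-butyldiphenylsilyloxy)-6-methyl-2-methylidenehept-5-en-1-yl]oxy}hex-5-enoate F8. Ring-closing metathesis with the catalyst of step 16 gives 4-methoxybenzyl (2R)-2-{2-[2,5-bis(methoxymethoxy)phenyl]-2-oxoethyl}-6-[(3E)-5-(tert-butyldiphenylsilyloxy)-4-methylpent-3-en-1-yl]-2,3,4,7-tetrahydrooxepine-2-carboxylate F9. Non-basic desilylation with HF·pyridine in THF/pyridine gives 4-methoxybenzyl (2R)-2-{2-[2,5-bis(methoxymethoxy)phenyl]-2-oxoethyl}-6-[(3E)-5-hydroxy-4-methylpent-3-en-1-yl]-2,3,4,7-tetrahydrooxepine-2-carboxylate F10. Steglich esterification with 29 gives 31. The price is that the ketone is free during these steps, so basic reagents are excluded.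

**Step 21.**
What may go wrong: acid-catalysed β-elimination of O1 from the now free β-alkoxy ketone (ring opening), ionisation of the allylic ester, and Friedel–Crafts alkylation of the electron-rich rings by the benzyl and methoxymethyl cations.
Fallback (it sets out from 30 and comes back at 32): the last two steps change places. Acidolysis of 30 (TFA/CH2Cl2, anisole, H2O), with the ketone still masked, gives (2R)-2-{[2-(2,5-dihydroxyphenyl)-1,3-dithian-2-yl]methyl}-6-[(3E)-5-{[(2E)-3-(4-hydroxyphenyl)prop-2-enoyl]oxy}-4-methylpent-3-en-1-yl]-2,3,4,7-tetrahydrooxepine-2-carboxylic acid F11. Alkylative dithiane hydrolysis (MeI, CaCO3, aqueous MeCN, argon) then gives 32 under near-neutral conditions.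

## Further compounds

F1 | step 7 | [2-(1,3-dioxolan-2-yl)ethyl]magnesium bromide | Br[Mg]CCC1OCCO1
F2 | step 7 | 4-(1,3-dioxolan-2-yl)-2-methylidenebutan-1-ol | OCC(=C)CCC1OCCO1
F3 | step 7 | [(2S)-2-[2-(1,3-dioxolan-2-yl)ethyl]oxiran-2-yl]methanol | OC[C@@]1(CCC2OCCO2)CO1
F4 | step 7 | (2R)-2-{[2-(2,5-bis(methoxymethoxy)phenyl)-1,3-dithian-2-yl]methyl}-4-(1,3-dioxolan-2-yl)butane-1,2-diol | O1CCOC1CC[C@@](O)(CC2(SCCCS2)c2cc(OCOC)ccc2OCOC)CO
F5 | step 7 | (2R)-2-{[2-(2,5-bis(methoxymethoxy)phenyl)-1,3-dithian-2-yl]methyl}-4-(1,3-dioxolan-2-yl)-2-hydroxybutanal | O1CCOC1CC[C@@](O)(CC2(SCCCS2)c2cc(OCOC)ccc2OCOC)C=O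
F6 | step 7 | (2R)-2-{[2-(2,5-bis(methoxymethoxy)phenyl)-1,3-dithian-2-yl]methyl}-4-(1,3-dioxolan-2-yl)-2-hydroxybutanoic acid | O1CCOC1CC[C@@](O)(CC2(SCCCS2)c2cc(OCOC)ccc2OCOC)C(=O)O
F7 | step 13 | zinc bis{(2R)-2-{[2-(2,5-bis(methoxymethoxy)phenyl)-1,3-dithian-2-yl]methyl}-4-(1,3-dioxolan-2-yl)-1-[(4-methoxyphenyl)methoxy]-1-oxobutan-2-olate} | [Zn](O[C@](CCC1OCCO1)(CC2(SCCCS2)c2cc(OCOC)ccc2OCOC)C(=O)OCc1ccc(OC)cc1)O[C@](CCC1OCCO1)(CC2(SCCCS2)c2cc(OCOC)ccc2OCOC)C(=O)OCc1ccc(OC)cc1
F8 | step 16 | 4-methoxybenzyl (2R)-2-{2-[2,5-bis(methoxymethoxy)phenyl]-2-oxoethyl}-2-{[(5E)-7-(tert-butyldiphenylsilyloxy)-6-methyl-2-methylidenehept-5-en-1-yl]oxy}hex-5-enoate | C=CCC[C@@](OCC(=C)CC/C=C(\C)CO[Si](c3ccccc3)(c3ccccc3)C(C)(C)C)(CC(=O)c2cc(OCOC)ccc2OCOC)C(=O)OCc1ccc(OC)cc1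
F9 | step 16 | 4-methoxybenzyl (2R)-2-{2-[2,5-bis(methoxymethoxy)phenyl]-2-oxoethyl}-6-[(3E)-5-(tert-butyldiphenylsilyloxy)-4-methylpent-3-en-1-yl]-2,3,4,7-tetrahydrooxepine-2-carboxylate | C/C(=C\CCC1=CCC[C@@](CC(=O)c2cc(OCOC)ccc2OCOC)(C(=O)OCc2ccc(OC)cc2)OC1)CO[Si](c1ccccc1)(c1ccccc1)C(C)(C)C
F10 | step 16 | 4-methoxybenzyl (2R)-2-{2-[2,5-bis(methoxymethoxy)phenyl]-2-oxoethyl}-6-[(3E)-5-hydroxy-4-methylpent-3-en-1-yl]-2,3,4,7-tetrahydrooxepine-2-carboxylate | C/C(=C\CCC1=CCC[C@@](CC(=O)c2cc(OCOC)ccc2OCOC)(C(=O)OCc2ccc(OC)cc2)OC1)CO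
F11 | step 21 | (2R)-2-{[2-(2,5-dihydroxyphenyl)-1,3-dithian-2-yl]methyl}-6-[(3E)-5-{[(2E)-3-(4-hydroxyphenyl)prop-2-enoyl]oxy}-4-methylpent-3-en-1-yl]-2,3,4,7-tetrahydrooxepine-2-carboxylic acid | C/C(=C\CCC1=CCC[C@@](CC2(SCCCS2)c2cc(O)ccc2O)(C(=O)O)OC1)COC(=O)/C=C/c1ccc(O)cc1
A1 | alternative 1 | methyl (2R)-2-[2-(2,5-dimethoxyphenyl)-2-oxoethyl]-6-[(3E)-5-(2,2-dimethylpropanoyloxy)-4-methylpent-3-en-1-yl]-2,3,4,7-tetrahydrooxepine-2-carboxylate | C/C(=C\CCC1=CCC[C@@](CC(=O)c2cc(OC)ccc2OC)(C(=O)OC)OC1)COC(=O)C(C)(C)C
A2 | alternative 1 | methyl (2R,5Z,9E)-2-[2-(2,5-dimethoxyphenyl)-2-oxoethyl]-11-(2,2-dimethylpropanoyloxy)-2-[(2-methoxyethoxy)methoxy]-10-methyl-6-(trimethylsilyl)undeca-5,9-dienoate | C/C(=C\CC/C(=C/CC[C@@](CC(=O)c1cc(OC)ccc1OC)(C(=O)OC)OCOCCOC)[Si](C)(C)C)COC(=O)C(C)(C)C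
A3 | alternative 1 | tin tetrachloride, SnCl4 | Cl[Sn](Cl)(Cl)Cl
A4 | alternative 2 | (2Z)-2-{(3E)-5-[(4-methoxyphenyl)methoxy]-4-methylpent-3-en-1-yl}pent-2-ene-1,5-diol | C/C(=C\CC/C(CO)=C/CCO)COCc1ccc(OC)cc1
A5 | alternative 2 | {(3E)-5-[(4-methoxyphenyl)methoxy]-4-methylpent-3-en-1-yl}magnesium bromide | C/C(=C\CC[Mg]Br)COCc1ccc(OC)cc1
A6 | alternative 2 | prop-2-yn-1-ol | C#CCO
A7 | alternative 2 | oxirane | C1CO1
A8 | alternative 2 | copper bromide dimethyl sulfide complex, CuBr·SMe2 | CSC.Br[Cu]
A9 | alternative 3 | methyl (2R)-2-{[2-(2,5-dimethoxyphenyl)-1,3-dioxolan-2-yl]methyl}-6-oxooxepane-2-carboxylate | O=C1CCC[C@@](CC2(OCCO2)c3cc(OC)ccc3OC)(C(=O)OC)OC1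
A10 | alternative 3 | methyl (2R)-7-diazo-2-{[2-(2,5-dimethoxyphenyl)-1,3-dioxolan-2-yl]methyl}-2-hydroxy-6-oxoheptanoate | [N-]=[N+]=CC(=O)CCC[C@@](CC2(OCCO2)c3cc(OC)ccc3OC)(C(=O)OC)O
A11 | alternative 3 | dirhodium tetraacetate, Rh2(OAc)4 | CC(=O)[O-].CC(=O)[O-].CC(=O)[O-].CC(=O)[O-].[Rh+2].[Rh+2]
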